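Ring is what you want from the next flask, and you must choose how to charge it: summer fed, or midnight with the starting material in from the start.

| flask | starting material | protic impurity | remark | time |
|---|---|---|---|---|
| red | 0.020 M (fed, over 1.5 h) | 0.065 M | run made earlier; the fed solution adds 0.20 times the starting volume |  |
| green | 0.050 M (fed, over 1.5 h) | 0.065 M | run made earlier; the fed solution adds 0.20 times the starting volume |  |
| summer | 0.065 M (fed, over 1.5 h) | 0.0650 M | the fed solution adds 0.20 times the starting volume | 5.0 h |
| midnight | 0.030 M | 0.0650 M | everything together at the start, the whole solution of starting material included, so that from the start the volume is larger by 0.20 times the starting volume | 5.0 h |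

| run | time / h | ring / % |
|---|---|---|
| red | 0.200 | 3.1 |
| red | 0.500 | 12.8 |
| red | 1.00 | 29.4 |
| red | 1.50 | 47.3 |
| red | 2.00 | 53.8 |
| red | 3.00 | 55.4 |
| red | 4.00 | 55.4 |
| green | 0.200 | 2.4 |
| green | 0.500 | 10.1 |
| green | 1.00 | 22.3 |
| green | 1.50 | 35.0 |
| green | 2.00 | 39.9 |
| green | 3.00 | 40.3 |
| green | 4.00 | 40.2 |

(readings scatter by 0.3 percentage points)

- amounts are per litre of the starting volume; all of the dose is in the solution fed
- what was read earlier has a scatter of 0.3 percentage points, one standard deviation
- a reading or a percentage of ring counts all its forms, free or not
- percentages count the whole charge, also what has not yet gone in

- which one finishes higher in amount of ring, in percent of the starting material charged ("neither" within 2 percentage points) (summer / midnight / neither)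
- amount of ring at the end, in percent of the starting material charged, summer
- amount of ring at the end, in percent of the starting material charged, midnight

**Step 1: read the doses.** Final ring is lower in the green run, at 40.2%, than in the red run, at 55.4%. Green had the larger charge. So a loss grows with c(starting material), and you need to know how much of it stands in each flask.

**Step 2: read the lifetime.** After the red feed stops, the gap to the plateau shrinks from 8.1 percentage points to 1.6 points in 0.500 h. That reads as a half-life of 0.214 h, or a lifetime of 0.308 h. The second gap, 1.6 points, rests on readings that each scatter by 0.3 points, so treat both as rough.

**Step 3: reckon the stock.** The feed lasts 7.02 half-lives, so inflow and loss come to balance. This is pseudo-high dilution. Summer holds c(starting material) = 11.1 mM, the standing concentration: feed rate times lifetime, over the volume at the end of the feed. Expect less, because summer's larger charge should shorten the lifetime. By the same reckoning, red stands at 3.43 mM and green at 8.56 mM.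

**Step 4: decide.** Midnight starts at 25.0 mM, which is 2.25 times summer's stock, though it falls as it reacts. Summer stands higher than green, so I expect it just under green's plateau and still above midnight. Charge summer. Leave the time as it is: 16.4 half-lives follow the feed.

The forecast also says summer, and it adds yields: 36% for summer and 24.5% for midnight. Its ground: “It points to a second-order self-reaction of the starting material competing with first-order ring closure.”

The flask gives summer, with 36.2% for summer against 22.5% for midnight.

    starting material → ring (k = 3.01 h⁻¹)
    2 starting material → open dimer (k = 660 M⁻¹ h⁻¹)
    starting material + protic impurity → quenched substrate (k = 1.08 M⁻¹ h⁻¹)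
    crystals ⇌ ring, rate k4*(cs4 - [ring]) while solid is left; crystals form when [ring] > cs4 (solubility = 6.70 mM, k = 13.9 h⁻¹)

During summer's feed, starting material closed to ring and paired to open dimer. At 1.50 h it stood at 7.72% of the charge, or 4.18 mM, which is lower than the reckoned 11.1 mM. By 2.50 h it was down to 0.132%, with open dimer at 63.1%. A neighbour of summer charged with 0.016 M reckons, with the same lifetime, to a standing concentration of 2.74 mM, less than red's, and it ends with ring at 59.1%.

(The readings are calculated for an exercise, noise included.)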